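All constants were set for the occasion; the run is a simulation.

I start from a one-step world, in which enzyme turns starting material into target and a charge either gets through in the time or does not, and I add the crystals afterwards.

    starting material + enzyme → target + enzyme, rate k1*[starting material]*[enzyme]/(1 + ([starting material]/Km1) + ([starting material]/Ksi1)^2) (Km1 = 1.4 mM, Ksi1 = 2.9 mM, k1 = 1.9 × 10⁶ M⁻¹ s⁻¹)
    crystals ⇌ target, rate k2*(cs2 - [target]) while solid is left; crystals form when [target] > cs2 (cs2 = 6.8 mM, k2 = 0.35 s⁻¹)

| setting | elm | ash | maple | oak | larch |
|---|---|---|---|---|---|
| starting material | 10 mM | 20 mM | 40 mM | 80 mM | 150 mM |
| enzyme | 0.71 µM | 0.71 µM | 0.71 µM | 0.71 µM | 0.71 µM |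
| time | 3.0 min | 3.0 min | 3.0 min | 3.0 min | 3.0 min |

- target is meant together with its crystals
- solid, in amounts per volume of the solution: crystals
- the concentration of target that is asked is that of its free form alone
- "hardly changes" means that all values lie within two and a half points (for a concentration: within two and a half percent of the largest)
- run time (elm): 3.0 min

- [target] (only what is free in solution) at the end for elm, ash, maple, oak, larch, in this order
- how that number moves from the first to the last of them (falls, then rises / falls all the way / rises all the way / rises, then falls / hardly changes)

I divide the rate law by [starting material] and integrate. The enzyme then has a budget for the run, rate constant times [enzyme] times time, which is the pure number 243. Clearing a charge costs its concentration over 1.4 mM, plus its square divided by 2 and by 2.9 mM squared; I drop a logarithm that is small beside these. The square is the mark of substrate inhibition. Setting cost equal to budget gives 58.2 mM, the clearing charge, at which the enzyme just finishes in the time.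

The charges of elm, ash and maple lie below it, and each is above the solubility, so I expect crystals and [target] at 6.8 mM in these flasks. Oak and larch lie above it, so I expect them still to be making target at the end, with [target] above solubility. Above it I keep the square term alone: the end [starting material] is the root of the charge squared less 2 times 2.9 mM squared times the budget, and the rate there is rate constant times [enzyme] times 2.9 mM squared over that [starting material]. Crystals take up target with a time of 2.86 s, shorter than the run, so I set [target] at 6.8 mM plus rate over 0.35 s⁻¹, which gives 7.47 mM for oak and 7.04 mM for larch. With elm, ash and maple at 6.8 mM, my row rises, then falls.

The forecast gives 6.8 mM, 6.8 mM and 6.8 mM for elm, ash and maple, 7.36 mM for oak and 7.03 mM for larch, so the row rises, then falls, and its ground for the last two is that “crystallisation runs at quasi-steady state”. For oak the forecast stands below my figure, and for larch it is close to mine.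

The flasks give 6.80 mM, 6.80 mM, 6.80 mM, 7.36 mM and 7.03 mM, and the row rises, then falls.

The row turns at 58 mM, close to the clearing charge; maple ends with 0 % of its starting material left and oak with 65 %. In larch the ceiling on dissolved target is the largest single effect: with that ceiling taken away, [target] at the end goes from 7.03 mM to 13.7 mM.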